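**Plan**

- Numbering (longipinane): C1(=O)–C2=C3(Me)–C4–C5–C6(Me2)–C7(O)–C8–C9(O)–C10(Me)–C11–C1, with cross-ring bonds C4–C10 and C5–C11. Rings: cyclohexenone C1–C2–C3–C4–C5–C11, cyclobutane C4–C5–C11–C10, cycloheptane C5–C6–C7–C8–C9–C10–C11.
- Enabling feature: read as C5–C4–C3(Me)–C2–C1–C11–C10(Me)–C9–C8–C7–C6(Me2), the fifteen skeletal carbons are an unbroken head-to-tail farnesyl chain. The ring bonds C5–C6, C5–C11 and C4–C10 are therefore the ones a sesquiterpene cyclase forms.
- Retrosynthesis: cut the two ester C–O bonds (tigloyl on O7, senecioyl on O9), remove the C9 and C7 oxygens and the C1 carbonyl to reach α-longipinene, then cut C4–C10, C5–C11 and C5–C6 to open all three rings to farnesyl diphosphate.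
- Forward: one enzymatic step closes C5–C6 (eleven-membered ring), then C5–C11 (six- and seven-membered rings), then C4–C10 (cyclobutane). C1 is then oxidized, C7 is oxygenated and its ketone desaturated to C8=C9, C9 gains oxygen by conjugate borylation, and a hydride-transfer esterification sets C7 and places the senecioate on O9 before the tiglate goes on O7.
- Stereochemistry: C4, C5, C10 and C11 come from the cyclase (absolute sense) and the cage (relative sense). C9 comes from a chiral copper–boryl catalyst. C7 comes from intramolecular hydride delivery from the C9 oxygen (anti).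

Key step: step 3

Assumption: the α-longipinene synthase chosen folds the chain to the (4R,5R,10S,11R) hydrocarbon [(1R,2S,7R,8R) in tricyclo[5.4.0.0(2,8)]undec-9-ene numbering]; a cyclase of the mirror-image series cannot be used.

**Route**

Step 1
Reactants: 1 (2E,6E)-farnesol
Product: 2 (2E,6E)-farnesyl bromide
Conditions: PBr3 (0.4 equiv), Et2O, −10 °C to 0 °C; used crude
Reagents that add atoms: phosphorus tribromide, BrP(Br)Br
Why: Bromination of a primary allylic alcohol through its phosphite ester (SN2); at low temperature bromide should enter at C1 without allylic transposition and both trisubstituted alkenes keep their E geometry.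

Step 2
Reactants: 2 (2E,6E)-farnesyl bromide
Product: 3 (2E,6E)-farnesyl diphosphate
Conditions: (n-Bu4N)3HP2O7 (2 equiv), MeCN, rt; Dowex 50W-X8 (NH4+ form), aq NH4HCO3/i-PrOH; cellulose chromatography; lyophilized as the ammonium salt
Reagents that add atoms: tris(tetrabutylammonium) hydrogen diphosphate, CCCC[N+](CCCC)(CCCC)CCCC.CCCC[N+](CCCC)(CCCC)CCCC.CCCC[N+](CCCC)(CCCC)CCCC.OP(=O)([O-])OP(=O)([O-])[O-]
Why: SN2 displacement of the primary allylic bromide by the diphosphate trianion, the standard chemical synthesis of allylic diphosphates; no stereocentre is formed and the alkene geometry is untouched.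

Step 3
Reactants: 3 (2E,6E)-farnesyl diphosphate
Product: 5 α-longipinene [(4R,5R,10S,11R)-longipin-2-ene], via nerolidyl diphosphate 4 (not isolated)
Conditions: recombinant α-longipinene synthase (His-tagged, from E. coli), MgCl2 (10 mM), HEPES pH 7.5, DTT, 10% glycerol, 30 °C, pentane overlay; silica (AgNO3-silica if co-products appear)
Reagents that add atoms: none
Why: Mg2+-assisted ionization of the diphosphate, with return to the tertiary carbon as 4 so that the chain can adopt the cisoid geometry, starts a cation–olefin cascade: C5 bonds to C6 of the terminal alkene (eleven-membered ring, secondary cation at C7), a 1,3-hydride shift from C5 to C7 gives the C5–C4–C3 allyl cation, the central alkene attacks C5 through C11 (tertiary cation at C10), the C3=C4 alkene attacks C10 through C4 (tertiary cation at C3), and loss of a proton from C2 leaves the C2=C3 alkene. This is the characterized reaction of α-longipinene synthases, and its closest non-enzymatic relative is a biomimetic cation–olefin polycyclization. Ring closures: C5–C6 is an 11-endo macrocyclization, C5–C11 is a transannular closure that divides the eleven-membered ring into the cyclohexene (6-exo) and the cycloheptane (7-endo), and C4–C10 is a 4-exo closure to the cyclobutane. C5 and C11 are set by the faces of the allyl cation and of the central alkene that the folded chain shows to each other in the active site, and C10 and C4 follow because the C6–C9 bridge can span C5 and C10 only cis on the cyclobutane and anti to the C1–C3 bridge; the absolute sense is that of the enzyme fold. The step must follow the longipinyl path and not the longibornyl path (attack on C10 through C3) or early proton loss to himachalenes: bond formation through C4 puts the charge on tertiary C3 whereas attack through C3 would put it on secondary C4, and the active-site contour holds C4 over C10.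

Step 4
Reactants: 5 α-longipinene
Product: 6 (4R,5S,10R,11R)-longipin-2-en-1-one
Conditions: Rh2(cap)4 [dirhodium tetrakis(caprolactamate)] (1 mol %), t-BuOOH (70% aq, 5 equiv), K2CO3, CH2Cl2, rt
Reagents that add atoms: tert-butyl hydroperoxide, CC(C)(C)OO
Why: Radical allylic oxidation: the tert-butylperoxyl radical abstracts hydrogen from C1, the only secondary allylic position (C4 is a cyclobutane bridgehead and the C3 methyl is primary), and the mixed peroxide collapses to the enone, as in the oxidation of α-pinene to verbenone; no stereocentre is formed or touched.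

Step 5
Reactants: 6 (4R,5S,10R,11R)-longipin-2-en-1-one
Product: 7 (4R,5S,7R,10R,11R)-7-hydroxylongipin-2-en-1-one
Conditions: P450BM3 (CYP102A1) variant selected from an active-site mutant library, E. coli lysate, NADP+ (cat.), glucose dehydrogenase, D-glucose, air, KPi buffer pH 8, 2% DMSO, 25 °C
Reagents that add atoms: dioxygen, O=O
Why: Proposed new method: the iron-oxo species of the enzyme abstracts hydrogen and returns hydroxyl at an accessible, electron-rich methylene; in 6 the enone deactivates its own side of the cage (C11, the C3 methyl and, through C10, C9), the cyclobutane C–H bonds are strong, and C7, next to the gem-dimethyl carbon C6 and far from the carbonyl, is the site to be fixed by directed evolution of the active site; the closest known reaction type is hydroxylation, by engineered P450BM3 variants, of the ring methylene next to the gem-dimethyl carbon of drimane-type terpenoids such as sclareolide; either C7 epimer serves because C7 becomes a carbonyl carbon in step 6 (the 7R alcohol is drawn).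

Step 6
Reactants: 7 (4R,5S,7R,10R,11R)-7-hydroxylongipin-2-en-1-one
Product: 9 (4R,5S,10R,11R)-longipina-2,8-diene-1,7-dione, via longipin-2-ene-1,7-dione 8 (not isolated)
Conditions: IBX (3.5 equiv), DMSO/PhF (1:2), 25 °C then 75 °C
Reagents that add atoms: none
Why: IBX oxidizes the secondary alcohol to ketone 8 and, on warming, dehydrogenates it through its enol (IBX ketone dehydrogenation); C6 is quaternary, so only C8–C9 can be desaturated, the reaction stops at the enone because C10 is quaternary, and the C1 enone has no enolizable hydrogen at the bridgehead C11.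

Step 7
Reactants: 9 (4R,5S,10R,11R)-longipina-2,8-diene-1,7-dione
Product: 11 (4R,5S,9R,10R,11R)-9-hydroxylongipin-2-ene-1,7-dione, via 9-pinacolboryl-1,7-dione 10 (not isolated)
Conditions: CuCl (5 mol %), NaOt-Bu (7 mol %), (R)-1-[(S)-2-(diphenylphosphino)ferrocenyl]ethyldicyclohexylphosphine (6 mol %; its mirror image if a test run shows the opposite face), B2pin2 (1.1 equiv), MeOH (2 equiv), THF, 0 °C; then NaBO3·4H2O, THF/pH 7 phosphate buffer, 0 °C
Reagents that add atoms: bis(pinacolato)diboron, CC1(C)OB(OC1(C)C)B1OC(C)(C)C(C)(C)O1 (boron of 10); sodium perborate, [Na+].[Na+].O[B-]1(O)OO[B-](O)(O)OO1 (oxygen of 11)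
Why: Copper-catalysed conjugate borylation: the ligated copper–boryl species adds across C8=C9 with boron on the β-carbon C9, methanol protonates the copper enolate at C8, and perborate replaces boron by hydroxyl with retention; the C2=C3 enone, whose β-carbon is fully substituted, should react far more slowly; because C6–C10 lie in a local mirror plane of the cage the substrate offers little facial bias, so the chiral ligand sets C9, boron being delivered to the Re face (the face turned toward C11); buffered oxidation and prompt use of 11 guard against retro-aldol epimerization and dehydration.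

Step 8
Reactants: 11 (4R,5S,9R,10R,11R)-9-hydroxylongipin-2-ene-1,7-dione; 12 3-methylbut-2-enal
Product: 13 (4R,5S,7R,9R,10R,11R)-7-hydroxy-9-(3-methylbut-2-enoyloxy)longipin-2-en-1-one
Conditions: SmI2 (0.3 equiv, premixed with 12), 12 (6 equiv), THF, −10 °C
Reagents that add atoms: none
Why: Evans–Tishchenko reaction: trivalent samarium (formed from SmI2 and the aldehyde) holds the adduct of the C9 alkoxide with 12 and the C7 carbonyl in a six-membered chelate, and the former aldehyde hydrogen is passed to C7 on the face that carries O9, so the new C7 hydroxyl is anti to O9 (7R) and the acyl group stays on O9 as the 3-methylbut-2-enoate; the C1 enone has no hydroxyl placed for six-membered delivery and is left alone, and the trans-1,3 oxygens on the ring cannot share a cyclic orthoester, which blocks acyl migration.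

Step 9
Reactants: 13 (4R,5S,7R,9R,10R,11R)-7-hydroxy-9-(3-methylbut-2-enoyloxy)longipin-2-en-1-one; 14 (E)-2-methylbut-2-enoyl chloride (tigloyl chloride)
Product: 15 (4R,5S,7R,9R,10R,11R)-9-(3-methylbut-2-enoyloxy)-7-[(E)-2-methylbut-2-enoyloxy]longipin-2-en-1-one
Conditions: 14 (3 equiv), pyridine, DMAP (0.2 equiv), CH2Cl2, 0 °C to 40 °C
Reagents that add atoms: none
Why: DMAP-catalysed acylation of the one remaining hydroxyl; pyridine in place of a trialkylamine avoids the vinylketene pathway that would deconjugate the acyl group, the E geometry of 14 is carried over, and no stereocentre is touched.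

**Compound list**

1 | (2E,6E)-farnesol | CC(C)=CCC/C(C)=C/CC/C(C)=C/CO | starting material
2 | (2E,6E)-farnesyl bromide | CC(C)=CCC/C(C)=C/CC/C(C)=C/CBr | intermediate
3 | (2E,6E)-farnesyl diphosphate (kept as the ammonium salt, drawn as the acid) | CC(C)=CCC/C(C)=C/CC/C(C)=C/COP(=O)(O)OP(=O)(O)O | intermediate
4 | (6E)-nerolidyl diphosphate, enzyme-bound (C3 configuration fixed by the enzyme, not assigned, lost on re-ionization) | CC(C)=CCC/C(C)=C/CCC(C)(C=C)OP(=O)(O)OP(=O)(O)O | intermediate (not isolated)
5 | α-longipinene, (4R,5R,10S,11R)-longipin-2-ene | C1CC[C@@]2(C)[C@@H]3CC=C(C)[C@H]2[C@@H]3C1(C)C | intermediate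
6 | (4R,5S,10R,11R)-longipin-2-en-1-one | C1CC[C@@]2(C)[C@@H]3C(=O)C=C(C)[C@H]2[C@@H]3C1(C)C | intermediate
7 | (4R,5S,7R,10R,11R)-7-hydroxylongipin-2-en-1-one | O[C@@H]1CC[C@@]2(C)[C@@H]3C(=O)C=C(C)[C@H]2[C@@H]3C1(C)C | intermediate
8 | (4R,5S,10R,11R)-longipin-2-ene-1,7-dione | O=C1CC[C@@]2(C)[C@@H]3C(=O)C=C(C)[C@H]2[C@@H]3C1(C)C | intermediate (not isolated)
9 | (4R,5S,10R,11R)-longipina-2,8-diene-1,7-dione | O=C1C=C[C@@]2(C)[C@@H]3C(=O)C=C(C)[C@H]2[C@@H]3C1(C)C | intermediate
10 | (4R,5S,9R,10R,11R)-9-(4,4,5,5-tetramethyl-1,3,2-dioxaborolan-2-yl)longipin-2-ene-1,7-dione | O=C1C[C@@H](B4OC(C)(C)C(C)(C)O4)[C@@]2(C)[C@@H]3C(=O)C=C(C)[C@H]2[C@@H]3C1(C)C | intermediate (not isolated)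
11 | (4R,5S,9R,10R,11R)-9-hydroxylongipin-2-ene-1,7-dione | O=C1C[C@@H](O)[C@@]2(C)[C@@H]3C(=O)C=C(C)[C@H]2[C@@H]3C1(C)C | intermediate
12 | 3-methylbut-2-enal | CC(C)=CC=O | starting material
13 | (4R,5S,7R,9R,10R,11R)-7-hydroxy-9-(3-methylbut-2-enoyloxy)longipin-2-en-1-one | O[C@@H]1C[C@@H](OC(=O)C=C(C)C)[C@@]2(C)[C@@H]3C(=O)C=C(C)[C@H]2[C@@H]3C1(C)C | intermediate
14 | (E)-2-methylbut-2-enoyl chloride (tigloyl chloride) | C/C=C(\C)C(=O)Cl | starting material
15 | (4R,5S,7R,9R,10R,11R)-9-(3-methylbut-2-enoyloxy)-7-[(E)-2-methylbut-2-enoyloxy]longipin-2-en-1-one | C/C=C(\C)C(=O)O[C@@H]1C[C@@H](OC(=O)C=C(C)C)[C@@]2(C)[C@@H]3C(=O)C=C(C)[C@H]2[C@@H]3C1(C)C | target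

**Step count**

Total steps: 9. Longest linear sequence: 9 steps (1 to 15).

**Steps most likely to fail**

Step 5. No enzyme variant may reach C7 with useful selectivity; hydroxylation could go to the less hindered C8 or to the allylic methyl instead. The fallback uses known chemistry, sets out from 6 and returns at 9. Amidyl-radical C–H bromination with N-bromo-N-tert-butyl-3,5-bis(trifluoromethyl)benzamide under visible light, which on drimane-type rings takes the methylene lying between two neopentyl positions, should give (8ξ)-8-bromolongipin-2-en-1-one F1. Dehydrobromination (LiBr, Li2CO3, DMF, 120 °C) should give longipina-2,8-dien-1-one F2 together with its double-bond isomer longipina-2,7-dien-1-one F3. The two need not be separated, because hydrogen abstraction from either leads to the same C7–C8–C9 allyl radical. Allylic oxidation as in step 4 (Rh2(cap)4, t-BuOOH) then gives 9. The weakness of this detour is oxygen capture at C9 instead of C7, which would divert part of the material into the regioisomeric enone, to be removed by chromatography.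

Step 7. Facial selectivity at C9 may be poor because the substrate is nearly mirror-symmetric there, boron may also add to the C2=C3 enone, or the β-hydroxy ketone may dehydrate or epimerize by retro-aldol during oxidative work-up. The fallback sets out from 9 and returns at 11. Catalyst-controlled nucleophilic epoxidation (9-amino-9-deoxy-epi-quinine trifluoroacetate salt or its quinidine-derived counterpart, aq H2O2, dioxane), acting through the iminium ion of the C7 ketone, should give (4R,5S,8S,9S,10R,11R)-8,9-epoxylongipin-2-ene-1,7-dione F4 with the epoxide oxygen on the face turned toward C11. Organoselenium reduction of the epoxy ketone (PhSeSePh, NaBH4, AcOH, EtOH, 0 °C) cleaves the C8–O bond and leaves the C9 hydroxyl of 11 with its configuration intact.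

Step 8. The conjugated aldehyde may be a reluctant hydride donor, may be consumed by pinacol coupling, or the β-hydroxy ketone may lose water on the Lewis acid before hydride transfer. The fallback sets out from 11 and returns at 15. The Evans–Tishchenko reaction is run with acetaldehyde (SmI2 cat., THF, −10 °C), its classical partner, to give (4R,5S,7R,9R,10R,11R)-9-acetoxy-7-hydroxylongipin-2-en-1-one F5. Acylation with 14 (pyridine, DMAP) gives (4R,5S,7R,9R,10R,11R)-9-acetoxy-7-[(E)-2-methylbut-2-enoyloxy]longipin-2-en-1-one F6. Selective methanolysis of the acetate (K2CO3 cat., MeOH, 0 °C), which the hindered conjugated ester should survive, gives (4R,5S,7R,9R,10R,11R)-9-hydroxy-7-[(E)-2-methylbut-2-enoyloxy]longipin-2-en-1-one F7. Acylation with 3-methylbut-2-enoyl chloride (CC(C)=CC(=O)Cl; pyridine, DMAP) then gives 15.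

Further compounds
F1 | step 5 | (4R,5S,8ξ,10R,11R)-8-bromolongipin-2-en-1-one (C8 epimer not defined; the centre is lost on elimination) | C1C(Br)C[C@@]2(C)[C@@H]3C(=O)C=C(C)[C@H]2[C@@H]3C1(C)C
F2 | step 5 | (4R,5S,10R,11R)-longipina-2,8-dien-1-one | C1C=C[C@@]2(C)[C@@H]3C(=O)C=C(C)[C@H]2[C@@H]3C1(C)C
F3 | step 5 | (4R,5S,10R,11R)-longipina-2,7-dien-1-one | C1=CC[C@@]2(C)[C@@H]3C(=O)C=C(C)[C@H]2[C@@H]3C1(C)C
F4 | step 7 | (4R,5S,8S,9S,10R,11R)-8,9-epoxylongipin-2-ene-1,7-dione | O=C1[C@H]4O[C@H]4[C@@]2(C)[C@@H]3C(=O)C=C(C)[C@H]2[C@@H]3C1(C)C
F5 | step 8 | (4R,5S,7R,9R,10R,11R)-9-acetoxy-7-hydroxylongipin-2-en-1-one | O[C@@H]1C[C@@H](OC(C)=O)[C@@]2(C)[C@@H]3C(=O)C=C(C)[C@H]2[C@@H]3C1(C)C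
F6 | step 8 | (4R,5S,7R,9R,10R,11R)-9-acetoxy-7-[(E)-2-methylbut-2-enoyloxy]longipin-2-en-1-one | C/C=C(\C)C(=O)O[C@@H]1C[C@@H](OC(C)=O)[C@@]2(C)[C@@H]3C(=O)C=C(C)[C@H]2[C@@H]3C1(C)C
F7 | step 8 | (4R,5S,7R,9R,10R,11R)-9-hydroxy-7-[(E)-2-methylbut-2-enoyloxy]longipin-2-en-1-one | C/C=C(\C)C(=O)O[C@@H]1C[C@@H](O)[C@@]2(C)[C@@H]3C(=O)C=C(C)[C@H]2[C@@H]3C1(C)C
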